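I nearly took the slowing of these runs for plain consumption of the reagents, and a smooth curve through them would have let that pass.

| flask | left-handed substrate | right-handed substrate | coupling partner | catalyst | remark |
|---|---|---|---|---|---|
| east | 14 mM | 14 mM | 1.5 equiv | 1 mol% | run made earlier |
| north-west | 22 mM | 22 mM | 1.5 equiv | 1 mol% | run made earlier |
| south-east | 10 mM | 10 mM | 1.5 equiv | 2 mol% | run made earlier |
| flask | 10 mM | 10 mM | 1.50 equiv | 1 mol% |  |

- east (time / min: left-handed product / %, left-handed substrate / %): 0.500: 33.1, 16.9; 1.50: 44.1, 6.6; 3.00: 47.8, 2.0; 4.00: 49.2, 1.1; 6.00: 50.2, 0; 8.00: 50.4, 0
- north-west (time / min: left-handed product / %, left-handed substrate / %): 0.500: 43.3, 6.5; 1.50: 48.4, 0.7; 3.00: 49.9, 0; 4.00: 48.9, 0; 6.00: 50.7, 0; 8.00: 50.1, 0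
- south-east (time / min: left-handed product / %, left-handed substrate / %): 0.667: 36.1, 13.1; 1.33: 42.0, 7.3; 2.50: 47.6, 2.6; 4.00: 48.3, 2.0; 8.00: 50.1, 0

(standard deviation of a reading: 0.5 percentage points)

- catalyst is single-handed; left-handed substrate and right-handed substrate are mirror images of each other, charged as a racemate, each of them at the stated concentration
- the analysis behind the earlier runs scatters by 0.5 percentage points, standard deviation

- factor on the rate of making left-handed product when 30% of the left-handed substrate and right-handed substrate together are converted if coupling partner is charged twice over
- factor on the rate when 30% of the left-handed substrate and right-handed substrate together are converted if catalyst is charged at 10 mol% instead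

In the east run the left-handed product stopped near 50.4%, so I counted left-handed substrate as the one reacting and as the limiting reagent. With x its fraction of own charge left, coupling partner stands at 0.5+x in the same measure. If the rate goes with catalyst, x and partner, then the logarithm of (0.5+x)/x is a clock whose pace stays steady while working catalyst stays steady, so reagent loss is already taken out of it.

In the first instants the east clock ran at 1.01 /min. The south-east run gave 0.993 /min, and loading times charge squared differs between them by a factor of only 1.02. That product therefore sets my scaling. In the middle the east pace was 0.658 /min, then 0.691 /min: it dropped once and then held. I read this as working catalyst falling to a plateau, not declining steadily. Later readings are too close to the scatter to add anything. My working share, the pace from 0.500 min to 3.00 min over the first pace, reads 0.675.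

The flask should start at 0.513 /min and reach x = 0.400 at about 0.791 min, which I placed inside the drop but towards its end, so as an approximation I used my working share there. At 10 mol% it arrives at about 0.0791 min, earlier than the first east reading, with the share near one, so I reckoned a factor of 14.8. Doubled partner gives 2.67 in partner and arrives at about 0.338 min, during the drop. Taking the share midway, I reckoned 3.31. The forecast, which gave 2.95 and 11.7 from “the catalyst dying first-order with time”, stood lower than my two figures.

The flask gave 3.42 and 15.5.

    coupling partner + catalyst + left-handed substrate → catalyst + left-handed product (k = 20000 /M²/s)
    coupling partner + catalyst + right-handed substrate → catalyst + right-handed product (k = 110 /M²/s)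
    catalyst ⇌ dormant form (K = 0.940, k = 0.0150 /s)

In it, catalyst stood at 62.5% at 0.800 min and at 51.6% at 4.00 min, with dormant form holding 48.4% of it. Put to use once more, the working share on the flask's first pace, with x at 2.7%, gave me a half-life of 1.90 min for left-handed substrate at 8.00 min, and the flask's half-life by its own step then was 2.2 min.

The runs were generated by integration for substances that don't exist; scatter was added.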